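The 2‑methoxy‑4‑pyranone ring is disconnected at the O1–C6 bond. The C4 carbonyl with the C5=C6 unit (C6 bearing the undecyl chain) is read as an ynone, and the C2(OMe)–O1 unit as a methyl ester viewed from its carbonyl oxygen, which is to serve as O1. The precursor is therefore the open‑chain methyl 16‑acetoxy‑2‑methyl‑3‑oxohexadec‑4‑ynoate, with the acetate already in place. An iodonium source should close the six‑membered ring through the ester oxygen, forming O1–C6 and a C5–I bond while keeping the methoxy group, so no O‑methylation is required. The C5 iodide is then exchanged for the last methyl group by cross‑coupling.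

Key step: step 6

Assumption: ring atoms are numbered O1, C2 (OMe), C3 (Me), C4 (C=O), C5, C6 (chain); the acidic CH(Me) carbon is C2 of the open‑chain ester and C3 of the ring, and all stereocentres on the way (none in the target) are carried as mixtures because they are erased later.

Step 1
Reactants: 1 11‑bromoundecan‑1‑ol; 2 3,3‑diethoxyprop‑1‑yne
Product: 6 14,14‑diethoxytetradec‑12‑yn‑1‑ol, via lithium 3,3‑diethoxyprop‑1‑yn‑1‑ide 3 (not isolated), via lithium 11‑bromoundecan‑1‑olate 4 (not isolated), via lithium 14,14‑diethoxytetradec‑12‑yn‑1‑olate 5 (not isolated)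
Conditions: 2 (2.4 equiv), n‑BuLi (2.2 equiv), THF, −78 °C; then 1, DMPU, −78 °C → rt; H2O
Reagents that add atoms: none
Why: SN2 alkylation of a lithium acetylide by a primary bromide, in which the hydroxyl is masked in the flask as its lithium alkoxide (a far weaker nucleophile than the acetylide) and the propargylic acetal is inert to base.

Step 2
Reactants: 6 14,14‑diethoxytetradec‑12‑yn‑1‑ol
Product: 7 14,14‑diethoxytetradec‑12‑yn‑1‑yl acetate
Conditions: Ac2O, pyridine, DMAP (cat.), CH2Cl2, 0 °C → rt
Reagents that add atoms: acetic anhydride, CC(=O)OC(C)=O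
Why: DMAP‑catalysed acetylation (nucleophilic acyl substitution) of the primary alcohol installs the final ester while the acetal and alkyne are untouched by the mildly basic medium.

Step 3
Reactants: 7 14,14‑diethoxytetradec‑12‑yn‑1‑yl acetate
Product: 8 14‑oxotetradec‑12‑yn‑1‑yl acetate
Conditions: HCO2H/H2O (9:1), CH2Cl2, rt
Reagents that add atoms: water, O
Why: Acid‑catalysed acetal hydrolysis, for which the electron‑poor propargylic acetal needs a fairly strong acid that the primary acetate tolerates at room temperature.

Step 4
Reactants: 8 14‑oxotetradec‑12‑yn‑1‑yl acetate; 9 methyl propionate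
Product: 12 methyl 16‑acetoxy‑3‑hydroxy‑2‑methylhexadec‑4‑ynoate (syn/anti mixture, racemic), via lithium enolate of methyl propionate 10 (not isolated), via lithium aldolate 11 (not isolated)
Conditions: 9 (1.2 equiv), LiN(i‑Pr)2 (1.15 equiv), THF, −78 °C; then 8, −78 °C; sat. aq. NH4Cl at −78 °C
Reagents that add atoms: none
Why: Aldol addition of the lithium ester enolate to the highly electrophilic ynal carbonyl at −78 °C should be much faster than attack on the remote acetate; the two new stereocentres form without control, which is acceptable because both are destroyed in steps 5 and 6.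

Step 5
Reactants: 12 methyl 16‑acetoxy‑3‑hydroxy‑2‑methylhexadec‑4‑ynoate
Product: 13 methyl 16‑acetoxy‑2‑methyl‑3‑oxohexadec‑4‑ynoate (racemic, in equilibrium with its enol)
Conditions: Dess–Martin periodinane (1.3 equiv), CH2Cl2, 0 °C → rt; aq. Na2S2O3/NaHCO3 wash; used promptly
Reagents that add atoms: none
Why: Dess–Martin oxidation of the secondary propargylic alcohol to the ynone proceeds under nearly neutral conditions that spare the acetate and avoid base‑induced reactions of the β‑keto ynone.

Step 6
Reactants: 13 methyl 16‑acetoxy‑2‑methyl‑3‑oxohexadec‑4‑ynoate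
Product: 15 11‑(3‑iodo‑6‑methoxy‑5‑methyl‑4‑oxo‑4H‑pyran‑2‑yl)undecyl acetate, via methoxy oxocarbenium chloride 14 (not isolated)
Conditions: ICl (1.1 equiv, solution in CH2Cl2, added slowly), CH2Cl2, −78 °C → 0 °C, dark, no base; aq. Na2S2O3/NaHCO3 quench
Reagents that add atoms: iodine monochloride, ClI
Why: Proposed new method: ICl delivers I+ to the alkyne of the keto tautomer, and the ester carbonyl oxygen captures the distal alkyne carbon in an anti addition, giving the cyclic 2‑methoxy oxocarbenium ion 14 with O1–C6 and C5–I in place; loss of the C3 proton, activated by both the C4 carbonyl and the oxocarbenium carbon, then gives the neutral methoxypyranone. The closest known reaction types are the ICl cyclisation of 2‑methoxyaryl alkynyl ketones to 3‑iodochromones and the TfOH‑promoted 6‑endo cyclisation of alkynyl 1,3‑diketones to 4‑pyranones. The single ring closes in the 6‑endo‑dig mode. No stereocentre is created, and the racemic CH(Me) centre of 13 (ring C3) disappears on deprotonation. The step needs 6‑endo over 5‑exo closure, which the conjugate polarisation of the ynone (positive charge at the β carbon, C6) should secure, and alkyne activation over iodination at C3, which is limited by the low enol content of the α‑methyl β‑keto ester under base‑free addition at −78 °C. It also needs proton loss from 14 to outrun demethylation by chloride, which the high acidity of the C3–H should ensure.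

Step 7
Reactants: 15 11‑(3‑iodo‑6‑methoxy‑5‑methyl‑4‑oxo‑4H‑pyran‑2‑yl)undecyl acetate
Product: 16 11‑(6‑methoxy‑3,5‑dimethyl‑4‑oxo‑4H‑pyran‑2‑yl)undecyl acetate
Conditions: MeZnCl (2.0 equiv), Pd(PPh3)4 (5 mol%), THF, rt → 50 °C
Reagents that add atoms: methylzinc chloride, C[Zn]Cl
Why: Negishi cross‑coupling (oxidative addition of zerovalent palladium into the activated alkenyl C5–I bond, transmetallation from zinc, reductive elimination) in a neutral, base‑free medium that leaves the acetate and the methoxy enol ether intact.

Compound list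
1 | 11‑bromoundecan‑1‑ol | OCCCCCCCCCCCBr | starting material
2 | 3,3‑diethoxyprop‑1‑yne (propargyl aldehyde diethyl acetal) | C#CC(OCC)OCC | starting material
3 | lithium 3,3‑diethoxyprop‑1‑yn‑1‑ide | [Li]C#CC(OCC)OCC | intermediate
4 | lithium 11‑bromoundecan‑1‑olate | [Li]OCCCCCCCCCCCBr | intermediate
5 | lithium 14,14‑diethoxytetradec‑12‑yn‑1‑olate | [Li]OCCCCCCCCCCCC#CC(OCC)OCC | intermediate
6 | 14,14‑diethoxytetradec‑12‑yn‑1‑ol | OCCCCCCCCCCCC#CC(OCC)OCC | intermediate
7 | 14,14‑diethoxytetradec‑12‑yn‑1‑yl acetate | CC(=O)OCCCCCCCCCCCC#CC(OCC)OCC | intermediate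
8 | 14‑oxotetradec‑12‑yn‑1‑yl acetate | CC(=O)OCCCCCCCCCCCC#CC=O | intermediate
9 | methyl propionate | CCC(=O)OC | starting material
10 | lithium enolate of methyl propionate (lithium 1‑methoxyprop‑1‑en‑1‑olate, double‑bond geometry not specified) | CC=C(OC)O[Li] | intermediate
11 | lithium aldolate, methyl 16‑acetoxy‑3‑(lithiooxy)‑2‑methylhexadec‑4‑ynoate (diastereomer mixture, racemic) | COC(=O)C(C)C(O[Li])C#CCCCCCCCCCCCOC(C)=O | intermediate
12 | methyl 16‑acetoxy‑3‑hydroxy‑2‑methylhexadec‑4‑ynoate (syn/anti mixture, racemic) | COC(=O)C(C)C(O)C#CCCCCCCCCCCCOC(C)=O | intermediate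
13 | methyl 16‑acetoxy‑2‑methyl‑3‑oxohexadec‑4‑ynoate (racemic) | COC(=O)C(C)C(=O)C#CCCCCCCCCCCCOC(C)=O | intermediate
14 | 6‑(11‑acetoxyundecyl)‑5‑iodo‑2‑methoxy‑3‑methyl‑4‑oxo‑3,4‑dihydropyrylium chloride (racemic) | COC1=[O+]C(CCCCCCCCCCCOC(C)=O)=C(I)C(=O)C1C.[Cl-] | intermediate
15 | 11‑(3‑iodo‑6‑methoxy‑5‑methyl‑4‑oxo‑4H‑pyran‑2‑yl)undecyl acetate | COc1oc(CCCCCCCCCCCOC(C)=O)c(I)c(=O)c1C | intermediate
16 | 11‑(6‑methoxy‑3,5‑dimethyl‑4‑oxo‑4H‑pyran‑2‑yl)undecyl acetate | COc1oc(CCCCCCCCCCCOC(C)=O)c(C)c(=O)c1C | target

Total step count: 7. Longest linear sequence: 7 steps.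

Steps most likely to fail

Step 6. Iodination may occur at the enolisable C3 position instead of at the alkyne, the closure may take the 5‑exo course, or chloride may demethylate the oxocarbenium ion before it loses its proton. The fallback uses known chemistry only, sets out from 13 and returns at 15. Conjugate addition of Et2NH to the ynone in EtOH, followed by hydrolysis of the enaminone with dilute HCl in THF (a formal hydration), should give methyl 16‑acetoxy‑2‑methyl‑3,5‑dioxohexadecanoate F1. DBU in toluene should lactonise this to 11‑(4‑hydroxy‑5‑methyl‑6‑oxo‑6H‑pyran‑2‑yl)undecyl acetate F2. Methylation on the lactone carbonyl oxygen with MeOSO2CF3 in CH2Cl2 should give 11‑(6‑methoxy‑5‑methyl‑4‑oxo‑4H‑pyran‑2‑yl)undecyl acetate F3, any 4‑methoxy‑2‑pyranone isomer being removed by chromatography. Electrophilic iodination of the only free ring position with N‑iodosuccinimide and catalytic TFA in MeCN should then give 15, from which step 7 proceeds unchanged.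

Step 1. The lithium alkoxide of the bromo alcohol may be O‑alkylated by a second molecule of bromide, or may aggregate the acetylide and leave C‑alkylation incomplete. The fallback separates protection from C–C bond formation, sets out from 1 and returns at 6. Dihydropyran and PPTS in CH2Cl2 should give 2‑((11‑bromoundecyl)oxy)tetrahydro‑2H‑pyran F4 (racemic). Alkylation of lithium acetylide 3 with this bromide in THF/DMPU should give 2‑((14,14‑diethoxytetradec‑12‑yn‑1‑yl)oxy)tetrahydro‑2H‑pyran F5. PPTS in EtOH at 50 °C should remove the tetrahydropyranyl group, the diethyl acetal surviving because its exchange with the solvent is degenerate, to give 6.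

Step 4. The lithium enolate may attack or deprotonate the acetate, or add in conjugate fashion to the ynal. The fallback replaces the basic lithium enolate by a zinc enolate, sets out from 8 and returns at 12. Methyl 2‑bromopropanoate and activated Zn in THF should form methyl 2‑(bromozincio)propanoate F6, which should add only to the aldehyde (Reformatsky reaction) and give 12 after work‑up with dilute HCl.

Further compounds
F1 | step 6 | methyl 16‑acetoxy‑2‑methyl‑3,5‑dioxohexadecanoate (racemic) | COC(=O)C(C)C(=O)CC(=O)CCCCCCCCCCCOC(C)=O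
F2 | step 6 | 11‑(4‑hydroxy‑5‑methyl‑6‑oxo‑6H‑pyran‑2‑yl)undecyl acetate | CC(=O)OCCCCCCCCCCCc1cc(O)c(C)c(=O)o1
F3 | step 6 | 11‑(6‑methoxy‑5‑methyl‑4‑oxo‑4H‑pyran‑2‑yl)undecyl acetate | COc1oc(CCCCCCCCCCCOC(C)=O)cc(=O)c1C
F4 | step 1 | 2‑((11‑bromoundecyl)oxy)tetrahydro‑2H‑pyran (racemic) | BrCCCCCCCCCCCOC1CCCCO1
F5 | step 1 | 2‑((14,14‑diethoxytetradec‑12‑yn‑1‑yl)oxy)tetrahydro‑2H‑pyran (racemic) | CCOC(OCC)C#CCCCCCCCCCCCOC1CCCCO1
F6 | step 4 | methyl 2‑(bromozincio)propanoate (racemic) | CC([Zn]Br)C(=O)OC
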